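**Plan**

1. Retrosynthesis: upper ring C is opened at O1–C2 (Mitsunobu etherification) and at C2–C1′ (aryllithium on a Weinreb amide), leaving a 3-benzyloxy-4-aryl-3,4-dihydrocoumarin. O1 is then excised from between C8a and C2 (retro-Baeyer–Villiger). The resulting indanone is cut at C4–C4a (reductive Heck) and at the enone C=C (aldol) into a bromoacetophenone and the lower-unit 6-carbaldehyde.
2. Enabling feature: upper ring C (O1, C2, C3, C4, C4a, C8a) is the five-membered carbocycle of a 3-aryl-indan-1-one (C2, C3, C4, C4a, C8a) with the single atom O1 inserted between aromatic C8a and C2. Its C4 carries C6 of the lower flavan-3,4-diol.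
3. Forward ring order: lower ring C (phenol opening of a chalcone epoxide), the indanone ring (Pd cyclisation), its expansion to the lactone (oxygen insertion), then reopening and reclosure as upper ring C.
4. Stereochemistry, lower unit: C2 and C3 from a Juliá–Colonna epoxidation (C2 inverted on ring closure), C4 from NaBH4 reduction.
5. Stereochemistry, upper unit: C4 from the chiral Pd catalyst, C3 from enolate hydroxylation anti to the C4 aryl, C2 from chelation-controlled reduction followed by Mitsunobu inversion.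

Key step: step 16

Remark on the target: read from the SMILES, the upper unit is a 2,3-cis-3,4-trans flavan-3-ol (2R,3R,4S) and the lower unit a 2,3-trans-3,4-trans flavan-3,4-diol (2R,3S,4R), joined C4→C6.

Assumption: the sense of induction of poly-L-leucine (step 5) and of the bisphosphine (step 15) is taken over from simple chalcones. If a test on the real substrate shows the opposite sense, the antipodal catalyst is used.

Abbreviation: ArL = (2R,3R,4R)-7,8-bis(benzyloxy)-2-[4-(benzyloxy)phenyl]-3,4-bis(tert-butyldimethylsilyloxy)chroman-6-yl, the protected lower unit. Flavan numbering (O1, C2, C3, C4, C4a, C5–C8, C8a) is used for both units.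

**Route**

Step 1
Reactants: 1 gallacetophenone (1-(2,3,4-trihydroxyphenyl)ethan-1-one)
Product: 2 1-[3,4-bis(benzyloxy)-2-hydroxyphenyl]ethan-1-one
Conditions: BnBr (2.1 equiv), K2CO3, DMF, rt
Reagents that add atoms: benzyl bromide, BrCc1ccccc1
Why: Williamson etherification, in which the 2-hydroxyl, held in a hydrogen bond to the acetyl oxygen, is the least reactive phenol and should stay free with two equivalents of BnBr.

Step 2
Reactants: 2 1-[3,4-bis(benzyloxy)-2-hydroxyphenyl]ethan-1-one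
Product: 3 1-[3,4-bis(benzyloxy)-5-bromo-2-hydroxyphenyl]ethan-1-one
Conditions: NBS, MeCN, 0 °C
Reagents that add atoms: N-bromosuccinimide, O=C1CCC(=O)N1Br
Why: Electrophilic aromatic bromination goes to C5, the only open position para to the free phenol and ortho to a benzyloxy group, and this carbon becomes C6 of the lower chromane.

Step 3
Reactants: 3 1-[3,4-bis(benzyloxy)-5-bromo-2-hydroxyphenyl]ethan-1-one
Product: 4 1-[3,4-bis(benzyloxy)-5-bromo-2-(methoxymethoxy)phenyl]ethan-1-one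
Conditions: NaH, MOMCl, DMF, 0 °C
Reagents that add atoms: chloromethyl methyl ether, COCCl
Why: O-Alkylation of the phenoxide (methoxymethyl protection) blocks Algar–Flynn–Oyamada-type cyclisation during the later epoxidation and installs a group that acid removes in step 6.

Step 4
Reactants: 4 1-[3,4-bis(benzyloxy)-5-bromo-2-(methoxymethoxy)phenyl]ethan-1-one; 5 4-(benzyloxy)benzaldehyde
Product: 6 (E)-1-[3,4-bis(benzyloxy)-5-bromo-2-(methoxymethoxy)phenyl]-3-[4-(benzyloxy)phenyl]prop-2-en-1-one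
Conditions: KOH, EtOH/THF, rt
Reagents that add atoms: none
Why: Claisen–Schmidt condensation of a methyl ketone with a non-enolisable aldehyde gives the E-chalcone under thermodynamic control.

Step 5
Reactants: 6 (E)-1-[3,4-bis(benzyloxy)-5-bromo-2-(methoxymethoxy)phenyl]-3-[4-(benzyloxy)phenyl]prop-2-en-1-one
Product: 7 [3,4-bis(benzyloxy)-5-bromo-2-(methoxymethoxy)phenyl]{(2R,3S)-3-[4-(benzyloxy)phenyl]oxiran-2-yl}methanone
Conditions: poly-L-leucine, urea·H2O2, DBU, THF, rt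
Reagents that add atoms: urea–hydrogen peroxide, NC(N)=O.OO
Why: Juliá–Colonna epoxidation, in which the helical poly-L-leucine delivers hydroperoxide to one face of the E-enone and should give the trans-(2R,3S)-epoxide, both new stereocentres being catalyst-controlled.

Step 6
Reactants: 7 [3,4-bis(benzyloxy)-5-bromo-2-(methoxymethoxy)phenyl]{(2R,3S)-3-[4-(benzyloxy)phenyl]oxiran-2-yl}methanone
Product: 9 (2R,3R)-7,8-bis(benzyloxy)-2-[4-(benzyloxy)phenyl]-6-bromo-3-hydroxychroman-4-one, via phenol epoxide 8 (not isolated)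
Conditions: HCl (conc., cat.), MeOH/THF, 55 °C
Reagents that add atoms: none
Why: Acid cleaves the methoxymethyl acetal and the freed phenol opens the epoxide at the benzylic carbon in a 6-endo mode with inversion while C3 is untouched, which should give the favoured 2,3-trans-dihydroflavonol (2R,3R).

Step 7
Reactants: 9 (2R,3R)-7,8-bis(benzyloxy)-2-[4-(benzyloxy)phenyl]-6-bromo-3-hydroxychroman-4-one
Product: 10 (2R,3S,4R)-7,8-bis(benzyloxy)-2-[4-(benzyloxy)phenyl]-6-bromochromane-3,4-diol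
Conditions: NaBH4, MeOH/THF, 0 °C
Reagents that add atoms: none
Why: Borohydride reduction of the chromanone, in which axial hydride attack on the half-chair with equatorial C2 aryl and C3 hydroxyl should give the equatorial C4 alcohol, that is the 3,4-trans diol with (4R) configuration under substrate control.

Step 8
Reactants: 10 (2R,3S,4R)-7,8-bis(benzyloxy)-2-[4-(benzyloxy)phenyl]-6-bromochromane-3,4-diol
Product: 11 (2R,3R,4R)-7,8-bis(benzyloxy)-2-[4-(benzyloxy)phenyl]-6-bromo-3,4-bis(tert-butyldimethylsilyloxy)chromane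
Conditions: TBSOTf, 2,6-lutidine, CH2Cl2, 0 °C to rt
Reagents that add atoms: tert-butyldimethylsilyl trifluoromethanesulfonate, CC(C)(C)[Si](C)(C)OS(=O)(=O)C(F)(F)F
Why: Silylation of both secondary alcohols with the reactive silyl triflate gives ethers that withstand the organolithium, hydroxide, Pd and peracid steps and leave under fluoride (the C3 descriptor changes from S to R by priority only).

Step 9
Reactants: 11 (2R,3R,4R)-7,8-bis(benzyloxy)-2-[4-(benzyloxy)phenyl]-6-bromo-3,4-bis(tert-butyldimethylsilyloxy)chromane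
Product: 13 (2R,3R,4R)-7,8-bis(benzyloxy)-2-[4-(benzyloxy)phenyl]-3,4-bis(tert-butyldimethylsilyloxy)chromane-6-carbaldehyde (ArL–CHO), via aryllithium 12 (not isolated)
Conditions: n-BuLi, THF, −78 °C; then DMF, −78 to 0 °C; H2O
Reagents that add atoms: N,N-dimethylformamide, CN(C)C=O
Why: Bromine–lithium exchange followed by formylation with DMF (Bouveault aldehyde synthesis) places the aldehyde exactly where step 2 fixed the bromine.

Step 10
Reactants: 14 2,3-dihydroxybenzaldehyde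
Product: 15 2,3-bis(benzyloxy)benzaldehyde
Conditions: BnBr, K2CO3, DMF, 60 °C
Reagents that add atoms: benzyl bromide, BrCc1ccccc1
Why: Williamson etherification of both phenols.

Step 11
Reactants: 15 2,3-bis(benzyloxy)benzaldehyde
Product: 16 2,3-bis(benzyloxy)-6-bromobenzaldehyde
Conditions: NBS, DMF, rt
Reagents that add atoms: N-bromosuccinimide, O=C1CCC(=O)N1Br
Why: Electrophilic aromatic bromination, in which the 3-benzyloxy group directs para to C6 while the 2-alkoxy group, twisted out of plane between two ortho substituents, is a weak director, as is known for 2,3-dialkoxybenzaldehydes.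

Step 12
Reactants: 16 2,3-bis(benzyloxy)-6-bromobenzaldehyde
Product: 17 rac-1-[2,3-bis(benzyloxy)-6-bromophenyl]ethan-1-ol
Conditions: MeMgBr, THF, 0 °C; aqueous work-up
Reagents that add atoms: methylmagnesium bromide, C[Mg]Br
Why: Grignard addition to the aldehyde, the racemic carbinol centre being removed in the next step.

Step 13
Reactants: 17 rac-1-[2,3-bis(benzyloxy)-6-bromophenyl]ethan-1-ol
Product: 18 1-[2,3-bis(benzyloxy)-6-bromophenyl]ethan-1-one
Conditions: Dess–Martin periodinane, CH2Cl2, rt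
Reagents that add atoms: none
Why: Dess–Martin oxidation of the benzylic alcohol to the methyl ketone under neutral conditions.

Step 14
Reactants: 18 1-[2,3-bis(benzyloxy)-6-bromophenyl]ethan-1-one; 13 ArL–CHO
Product: 19 (E)-1-[2,3-bis(benzyloxy)-6-bromophenyl]-3-ArL-prop-2-en-1-one
Conditions: KOH, EtOH/THF, rt
Reagents that add atoms: none
Why: Claisen–Schmidt condensation of the methyl ketone with the non-enolisable aldehyde gives the E-enone, and alkyl silyl ethers tolerate hydroxide at room temperature.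

Step 15
Reactants: 19 (E)-1-[2,3-bis(benzyloxy)-6-bromophenyl]-3-ArL-prop-2-en-1-one
Product: 20 (3R)-6,7-bis(benzyloxy)-3-ArL-indan-1-one
Conditions: Pd(OAc)2 (10 mol %), (R)-3,5-Xyl-MeO-BIPHEP (12 mol %), iPr2NEt, DMF/ethylene glycol, 90 °C
Reagents that add atoms: none
Why: Asymmetric intramolecular reductive Heck reaction (formally a 5-endo conjugate arylation of the enone, the amine serving as hydride donor), in which the chiral bisphosphine on palladium selects the enone face and so sets indanone C3 as (3R), the remote lower-unit centres having little influence.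

Step 16
Reactants: 20 (3R)-6,7-bis(benzyloxy)-3-ArL-indan-1-one
Product: 22 (4R)-7,8-bis(benzyloxy)-4-ArL-chroman-2-one, via Criegee adduct 21 (not isolated)
Conditions: mCPBA, CH2Cl2, 0 °C to rt
Reagents that add atoms: 3-chloroperbenzoic acid, OOC(=O)c1cccc(Cl)c1
Why: Baeyer–Villiger oxidation: the peracid adds to the C1 carbonyl to give Criegee adduct 21, and aromatic carbon C7a then shifts from C1 to the proximal peroxide oxygen as 3-chlorobenzoate leaves, which creates the C8a–O1 and O1–C2 bonds of the future flavan. The closest known reaction type is the oxidation of 1-indanones to 3,4-dihydrocoumarins with aryl migration. The six-membered lactone arises by ring expansion of the five-membered ketone through this 1,2-shift, not by cyclisation of an open chain. No stereocentre is created, since the migrating carbon is sp2 and indanone C3, remote from the reacting bonds, becomes lactone C4 with unchanged configuration. The step needs migration of the aryl carbon in preference to the C2 methylene, which the electron-rich ring (benzyloxy group ortho to the migrating carbon) against a primary alkyl competitor secures, and it needs the peracid to spare the benzyloxyarenes and silyl ethers, for which low temperature and the absence of strong acid are chosen.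

Step 17
Reactants: 22 (4R)-7,8-bis(benzyloxy)-4-ArL-chroman-2-one
Product: 24 (3R,4R)-7,8-bis(benzyloxy)-3-hydroxy-4-ArL-chroman-2-one, via potassium enolate 23 (not isolated)
Conditions: KN(SiMe3)2, THF, −78 °C; then 2-(phenylsulfonyl)-3-phenyloxaziridine, −78 °C; AcOH
Reagents that add atoms: 2-(phenylsulfonyl)-3-phenyloxaziridine, O=S(=O)(N1OC1c1ccccc1)c1ccccc1
Why: Davis oxidation of the lactone enolate, in which the oxaziridine should approach the face anti to the pseudo-axial C4 aryl group and so give the 3,4-trans (3R) alcohol under substrate control.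

Step 18
Reactants: 24 (3R,4R)-7,8-bis(benzyloxy)-3-hydroxy-4-ArL-chroman-2-one
Product: 25 (3R,4R)-3,7,8-tris(benzyloxy)-4-ArL-chroman-2-one
Conditions: BnBr, Ag2O, CH2Cl2, rt, dark
Reagents that add atoms: benzyl bromide, BrCc1ccccc1
Why: Silver-oxide-mediated benzylation (Purdie-type etherification) is essentially neutral, so the aryl lactone and the α-stereocentre survive, and the benzyl ether can chelate in step 21 and leaves in the final hydrogenolysis.

Step 19
Reactants: 25 (3R,4R)-3,7,8-tris(benzyloxy)-4-ArL-chroman-2-one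
Product: 26 (2R,3R)-2-(benzyloxy)-3-[3,4-bis(benzyloxy)-2-hydroxyphenyl]-N-methoxy-N-methyl-3-ArL-propanamide
Conditions: MeNH(OMe)·HCl, iPrMgCl, THF, −20 °C; aqueous work-up
Reagents that add atoms: N,O-dimethylhydroxylamine hydrochloride, CNOC.Cl
Why: Aminolysis of the aryl lactone by the magnesium amide of N,O-dimethylhydroxylamine (Weinreb amide formation) frees the C8a phenol and gives an acyl group that accepts exactly one organolithium.

Step 20
Reactants: 26 (2R,3R)-2-(benzyloxy)-3-[3,4-bis(benzyloxy)-2-hydroxyphenyl]-N-methoxy-N-methyl-3-ArL-propanamide; 27 1-(benzyloxy)-4-bromobenzene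
Product: 29 (2R,3R)-2-(benzyloxy)-1-[4-(benzyloxy)phenyl]-3-[3,4-bis(benzyloxy)-2-hydroxyphenyl]-3-ArL-propan-1-one, via 4-(benzyloxy)phenyllithium 28 (not isolated)
Conditions: 27, n-BuLi, THF, −78 °C; then 26 (3 equiv of aryllithium per amide), −78 to −40 °C; H2O
Reagents that add atoms: none
Why: Aryllithium addition to a Weinreb amide, in which the chelated tetrahedral adduct survives until work-up so that no tertiary alcohol forms, one extra equivalent of the aryllithium being consumed by the phenol.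

Step 21
Reactants: 29 (2R,3R)-2-(benzyloxy)-1-[4-(benzyloxy)phenyl]-3-[3,4-bis(benzyloxy)-2-hydroxyphenyl]-3-ArL-propan-1-one
Product: 30 (1S,2R,3R)-2-(benzyloxy)-1-[4-(benzyloxy)phenyl]-3-[3,4-bis(benzyloxy)-2-hydroxyphenyl]-3-ArL-propan-1-ol
Conditions: Zn(BH4)2, Et2O/CH2Cl2, −30 to 0 °C
Reagents that add atoms: none
Why: Chelation-controlled (Cram chelate) reduction, in which zinc bridges the ketone and α-benzyloxy oxygens and hydride enters from the side of the α-hydrogen, away from the diarylmethyl group, to give the anti (1S) alcohol.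

Step 22
Reactants: 30 (1S,2R,3R)-2-(benzyloxy)-1-[4-(benzyloxy)phenyl]-3-[3,4-bis(benzyloxy)-2-hydroxyphenyl]-3-ArL-propan-1-ol
Product: 31 (2R,3R,4R)-3,7,8-tris(benzyloxy)-2-[4-(benzyloxy)phenyl]-4-ArL-chromane
Conditions: PPh3, DIAD, THF, 0 °C
Reagents that add atoms: none
Why: Intramolecular Mitsunobu etherification, in which the phenol displaces the activated benzylic oxygen in a 6-exo-tet SN2 closure with inversion, so that the anti alcohol gives the 2,3-cis (2R) flavan.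

Step 23
Reactants: 31 (2R,3R,4R)-3,7,8-tris(benzyloxy)-2-[4-(benzyloxy)phenyl]-4-ArL-chromane
Product: 32 (2R,3R,4R)-3,7,8-tris(benzyloxy)-2-[4-(benzyloxy)phenyl]-4-[(2R,3S,4R)-7,8-bis(benzyloxy)-2-[4-(benzyloxy)phenyl]-3,4-dihydroxychroman-6-yl]chromane
Conditions: Bu4NF, THF, 0 °C to rt
Reagents that add atoms: none
Why: Fluoride-induced cleavage of both silyl ethers, to which benzyl ethers are inert.

Step 24
Reactants: 32 (2R,3R,4R)-3,7,8-tris(benzyloxy)-2-[4-(benzyloxy)phenyl]-4-[(2R,3S,4R)-7,8-bis(benzyloxy)-2-[4-(benzyloxy)phenyl]-3,4-dihydroxychroman-6-yl]chromane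
Product: 33 (2R,3R,4S)-2-(4-hydroxyphenyl)-4-[(2R,3S,4R)-3,4,7,8-tetrahydroxy-2-(4-hydroxyphenyl)chroman-6-yl]chromane-3,7,8-triol (CNP0391561.5)
Conditions: H2 (1 atm), Pd(OH)2/C, THF/MeOH, rt
Reagents that add atoms: none
Why: Hydrogenolysis of the seven benzyl ethers over Pearlman's catalyst under neutral conditions, which should leave the flavan C2–O1 bonds and the benzylic C4 hydroxyl intact, gives the free polyphenol.

**Compound list**

1 | gallacetophenone | CC(=O)c1ccc(O)c(O)c1O | starting material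
2 | 1-[3,4-bis(benzyloxy)-2-hydroxyphenyl]ethan-1-one | CC(=O)c1ccc(OCc2ccccc2)c(OCc2ccccc2)c1O | intermediate
3 | 1-[3,4-bis(benzyloxy)-5-bromo-2-hydroxyphenyl]ethan-1-one | CC(=O)c1cc(Br)c(OCc2ccccc2)c(OCc2ccccc2)c1O | intermediate
4 | 1-[3,4-bis(benzyloxy)-5-bromo-2-(methoxymethoxy)phenyl]ethan-1-one | CC(=O)c1cc(Br)c(OCc2ccccc2)c(OCc2ccccc2)c1OCOC | intermediate
5 | 4-(benzyloxy)benzaldehyde | O=Cc1ccc(OCc2ccccc2)cc1 | starting material
6 | (E)-1-[3,4-bis(benzyloxy)-5-bromo-2-(methoxymethoxy)phenyl]-3-[4-(benzyloxy)phenyl]prop-2-en-1-one | O=C(/C=C/c1ccc(OCc2ccccc2)cc1)c1cc(Br)c(OCc2ccccc2)c(OCc2ccccc2)c1OCOC | intermediate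
7 | [3,4-bis(benzyloxy)-5-bromo-2-(methoxymethoxy)phenyl]{(2R,3S)-3-[4-(benzyloxy)phenyl]oxiran-2-yl}methanone | O=C([C@@H]1O[C@H]1c2ccc(OCc3ccccc3)cc2)c4cc(Br)c(OCc5ccccc5)c(OCc6ccccc6)c4OCOC | intermediate
8 | [3,4-bis(benzyloxy)-5-bromo-2-hydroxyphenyl]{(2R,3S)-3-[4-(benzyloxy)phenyl]oxiran-2-yl}methanone (phenol epoxide, not isolated) | O=C([C@@H]1O[C@H]1c2ccc(OCc3ccccc3)cc2)c4cc(Br)c(OCc5ccccc5)c(OCc6ccccc6)c4O | intermediate
9 | (2R,3R)-7,8-bis(benzyloxy)-2-[4-(benzyloxy)phenyl]-6-bromo-3-hydroxychroman-4-one | Brc3cc4c(c(OCc5ccccc5)c3OCc5ccccc5)O[C@H](c3ccc(OCc5ccccc5)cc3)[C@@H](O)C4=O | intermediate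
10 | (2R,3S,4R)-7,8-bis(benzyloxy)-2-[4-(benzyloxy)phenyl]-6-bromochromane-3,4-diol | Brc3cc4c(c(OCc5ccccc5)c3OCc5ccccc5)O[C@H](c3ccc(OCc5ccccc5)cc3)[C@@H](O)[C@@H]4O | intermediate
11 | (2R,3R,4R)-7,8-bis(benzyloxy)-2-[4-(benzyloxy)phenyl]-6-bromo-3,4-bis(tert-butyldimethylsilyloxy)chromane (ArL–Br) | Brc3cc4c(c(OCc5ccccc5)c3OCc5ccccc5)O[C@H](c3ccc(OCc5ccccc5)cc3)[C@@H](O[Si](C)(C)C(C)(C)C)[C@@H]4O[Si](C)(C)C(C)(C)C | intermediate
12 | 6-lithio derivative of 11 (ArL–Li, not isolated) | [Li]c3cc4c(c(OCc5ccccc5)c3OCc5ccccc5)O[C@H](c3ccc(OCc5ccccc5)cc3)[C@@H](O[Si](C)(C)C(C)(C)C)[C@@H]4O[Si](C)(C)C(C)(C)C | intermediate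
13 | (2R,3R,4R)-7,8-bis(benzyloxy)-2-[4-(benzyloxy)phenyl]-3,4-bis(tert-butyldimethylsilyloxy)chromane-6-carbaldehyde (ArL–CHO) | O=Cc3cc4c(c(OCc5ccccc5)c3OCc5ccccc5)O[C@H](c3ccc(OCc5ccccc5)cc3)[C@@H](O[Si](C)(C)C(C)(C)C)[C@@H]4O[Si](C)(C)C(C)(C)C | intermediate
14 | 2,3-dihydroxybenzaldehyde | O=Cc1cccc(O)c1O | starting material
15 | 2,3-bis(benzyloxy)benzaldehyde | O=Cc1cccc(OCc2ccccc2)c1OCc1ccccc1 | intermediate
16 | 2,3-bis(benzyloxy)-6-bromobenzaldehyde | O=Cc1c(Br)ccc(OCc2ccccc2)c1OCc1ccccc1 | intermediate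
17 | rac-1-[2,3-bis(benzyloxy)-6-bromophenyl]ethan-1-ol | CC(O)c1c(Br)ccc(OCc2ccccc2)c1OCc1ccccc1 | intermediate
18 | 1-[2,3-bis(benzyloxy)-6-bromophenyl]ethan-1-one | CC(=O)c1c(Br)ccc(OCc2ccccc2)c1OCc1ccccc1 | intermediate
19 | (E)-1-[2,3-bis(benzyloxy)-6-bromophenyl]-3-ArL-prop-2-en-1-one | O=C(/C=C/c3cc4c(c(OCc5ccccc5)c3OCc5ccccc5)O[C@H](c3ccc(OCc5ccccc5)cc3)[C@@H](O[Si](C)(C)C(C)(C)C)[C@@H]4O[Si](C)(C)C(C)(C)C)c1c(Br)ccc(OCc2ccccc2)c1OCc1ccccc1 | intermediate
20 | (3R)-6,7-bis(benzyloxy)-3-ArL-indan-1-one | O=C1C[C@@H](c3cc4c(c(OCc5ccccc5)c3OCc5ccccc5)O[C@H](c3ccc(OCc5ccccc5)cc3)[C@@H](O[Si](C)(C)C(C)(C)C)[C@@H]4O[Si](C)(C)C(C)(C)C)c2ccc(OCc5ccccc5)c(OCc5ccccc5)c12 | intermediate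
21 | Criegee adduct: (3R)-6,7-bis(benzyloxy)-1-hydroxy-3-ArL-indan-1-yl 3-chloroperoxybenzoate, C1 epimers (not isolated) | OC1(OOC(=O)c6cccc(Cl)c6)C[C@@H](c3cc4c(c(OCc5ccccc5)c3OCc5ccccc5)O[C@H](c3ccc(OCc5ccccc5)cc3)[C@@H](O[Si](C)(C)C(C)(C)C)[C@@H]4O[Si](C)(C)C(C)(C)C)c2ccc(OCc5ccccc5)c(OCc5ccccc5)c12 | intermediate
22 | (4R)-7,8-bis(benzyloxy)-4-ArL-chroman-2-one | O=C1C[C@@H](c3cc4c(c(OCc5ccccc5)c3OCc5ccccc5)O[C@H](c3ccc(OCc5ccccc5)cc3)[C@@H](O[Si](C)(C)C(C)(C)C)[C@@H]4O[Si](C)(C)C(C)(C)C)c2ccc(OCc5ccccc5)c(OCc5ccccc5)c2O1 | intermediate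
23 | potassium enolate of 22 (not isolated) | [K+].[O-]C1=C[C@@H](c3cc4c(c(OCc5ccccc5)c3OCc5ccccc5)O[C@H](c3ccc(OCc5ccccc5)cc3)[C@@H](O[Si](C)(C)C(C)(C)C)[C@@H]4O[Si](C)(C)C(C)(C)C)c2ccc(OCc5ccccc5)c(OCc5ccccc5)c2O1 | intermediate
24 | (3R,4R)-7,8-bis(benzyloxy)-3-hydroxy-4-ArL-chroman-2-one (3,4-trans) | O=C1Oc2c(ccc(OCc5ccccc5)c2OCc5ccccc5)[C@H](c3cc4c(c(OCc5ccccc5)c3OCc5ccccc5)O[C@H](c3ccc(OCc5ccccc5)cc3)[C@@H](O[Si](C)(C)C(C)(C)C)[C@@H]4O[Si](C)(C)C(C)(C)C)[C@H]1O | intermediate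
25 | (3R,4R)-3,7,8-tris(benzyloxy)-4-ArL-chroman-2-one | O=C1Oc2c(ccc(OCc5ccccc5)c2OCc5ccccc5)[C@H](c3cc4c(c(OCc5ccccc5)c3OCc5ccccc5)O[C@H](c3ccc(OCc5ccccc5)cc3)[C@@H](O[Si](C)(C)C(C)(C)C)[C@@H]4O[Si](C)(C)C(C)(C)C)[C@H]1OCc6ccccc6 | intermediate
26 | (2R,3R)-2-(benzyloxy)-3-[3,4-bis(benzyloxy)-2-hydroxyphenyl]-N-methoxy-N-methyl-3-ArL-propanamide | CON(C)C(=O)[C@H](OCc6ccccc6)[C@@H](c3cc4c(c(OCc5ccccc5)c3OCc5ccccc5)O[C@H](c3ccc(OCc5ccccc5)cc3)[C@@H](O[Si](C)(C)C(C)(C)C)[C@@H]4O[Si](C)(C)C(C)(C)C)c1ccc(OCc5ccccc5)c(OCc5ccccc5)c1O | intermediate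
27 | 1-(benzyloxy)-4-bromobenzene | Brc1ccc(OCc2ccccc2)cc1 | starting material
28 | 4-(benzyloxy)phenyllithium (not isolated) | [Li]c1ccc(OCc2ccccc2)cc1 | intermediate
29 | (2R,3R)-2-(benzyloxy)-1-[4-(benzyloxy)phenyl]-3-[3,4-bis(benzyloxy)-2-hydroxyphenyl]-3-ArL-propan-1-one | O=C(c1ccc(OCc2ccccc2)cc1)[C@H](OCc6ccccc6)[C@@H](c3cc4c(c(OCc5ccccc5)c3OCc5ccccc5)O[C@H](c3ccc(OCc5ccccc5)cc3)[C@@H](O[Si](C)(C)C(C)(C)C)[C@@H]4O[Si](C)(C)C(C)(C)C)c1ccc(OCc5ccccc5)c(OCc5ccccc5)c1O | intermediate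
30 | (1S,2R,3R)-2-(benzyloxy)-1-[4-(benzyloxy)phenyl]-3-[3,4-bis(benzyloxy)-2-hydroxyphenyl]-3-ArL-propan-1-ol (anti) | O[C@@H](c1ccc(OCc2ccccc2)cc1)[C@H](OCc6ccccc6)[C@@H](c3cc4c(c(OCc5ccccc5)c3OCc5ccccc5)O[C@H](c3ccc(OCc5ccccc5)cc3)[C@@H](O[Si](C)(C)C(C)(C)C)[C@@H]4O[Si](C)(C)C(C)(C)C)c1ccc(OCc5ccccc5)c(OCc5ccccc5)c1O | intermediate
31 | (2R,3R,4R)-3,7,8-tris(benzyloxy)-2-[4-(benzyloxy)phenyl]-4-ArL-chromane (2,3-cis-3,4-trans) | O(Cc6ccccc6)c1ccc([C@H]2Oc3c(ccc(OCc5ccccc5)c3OCc5ccccc5)[C@H](c3cc4c(c(OCc5ccccc5)c3OCc5ccccc5)O[C@H](c3ccc(OCc5ccccc5)cc3)[C@@H](O[Si](C)(C)C(C)(C)C)[C@@H]4O[Si](C)(C)C(C)(C)C)[C@H]2OCc6ccccc6)cc1 | intermediate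
32 | (2R,3R,4R)-3,7,8-tris(benzyloxy)-2-[4-(benzyloxy)phenyl]-4-[(2R,3S,4R)-7,8-bis(benzyloxy)-2-[4-(benzyloxy)phenyl]-3,4-dihydroxychroman-6-yl]chromane | O(Cc6ccccc6)c1ccc([C@H]2Oc3c(ccc(OCc5ccccc5)c3OCc5ccccc5)[C@H](c3cc4c(c(OCc5ccccc5)c3OCc5ccccc5)O[C@H](c3ccc(OCc5ccccc5)cc3)[C@@H](O)[C@@H]4O)[C@H]2OCc6ccccc6)cc1 | intermediate
33 | (2R,3R,4S)-2-(4-hydroxyphenyl)-4-[(2R,3S,4R)-3,4,7,8-tetrahydroxy-2-(4-hydroxyphenyl)chroman-6-yl]chromane-3,7,8-triol (CNP0391561.5) | Oc1ccc([C@H]2Oc3c(ccc(O)c3O)[C@H](c3cc4c(c(O)c3O)O[C@H](c3ccc(O)cc3)[C@@H](O)[C@@H]4O)[C@H]2O)cc1 | target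

**Totals**

Total step count: 24. Longest linear sequence: 20 steps (steps 1–9, then 14–24); the second branch (steps 10–13) joins at step 14.

**Steps most likely to fail**

Step 15 (reductive Heck). The 5-endo insertion at an aryl–palladium centre flanked by the acyl group, onto an enone terminus carrying a bulky ortho-substituted aryl, may be slower than hydrodebromination, and face selection by the ligand may be poor. Fallback, setting out from ketone 18 and returning at indanone 20: Miyaura borylation of 18 (B2pin2, PdCl2(dppf), KOAc, dioxane, 80 °C) would give 1-[2,3-bis(benzyloxy)-6-(4,4,5,5-tetramethyl-1,3,2-dioxaborolan-2-yl)phenyl]ethan-1-one F1. Pyrrolidine-catalysed condensation of F1 with aldehyde 13 would give the boronate chalcone (E)-1-[2,3-bis(benzyloxy)-6-(4,4,5,5-tetramethyl-1,3,2-dioxaborolan-2-yl)phenyl]-3-ArL-prop-2-en-1-one F2. A rhodium-catalysed asymmetric intramolecular 1,4-addition ([RhCl(C2H4)2]2, MonoPhos antipode chosen for the (3R) product, aqueous K3PO4, toluene, 80 °C) would then close the five-membered ring by transmetalation and enone insertion, with no aryl halide reduction pathway open, and deliver 20.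

Step 16 (Baeyer–Villiger, key step). Peracid addition to the electron-rich carbonyl flanked by the C7 benzyloxy group may be sluggish. Forcing it could bring hydroxylation of the benzyloxyarenes or, if acid catalysis is needed, loss of the benzylic silyl ether. Fallback, setting out from bromide 11 (through aryllithium 12) and returning at lactone 22, which builds the same 4-aryl-dihydrocoumarin without oxygen insertion: 12 is quenched with 2-isopropoxy-4,4,5,5-tetramethyl-1,3,2-dioxaborolane to give the lower-unit pinacol boronate ArL–B(pin) F3. Commercial 7,8-dihydroxycoumarin is benzylated (BnBr, K2CO3, DMF) to 7,8-bis(benzyloxy)-2H-chromen-2-one F4. A Hayashi–Miyaura asymmetric 1,4-addition of F3 to F4 (Rh(acac)(C2H4)2, Segphos antipode chosen for the (4R) product, aqueous KOH, dioxane, 60 °C) would set C4 under catalyst control and give 22.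

Step 22 (Mitsunobu closure). The oxyphosphonium intermediate sits on a carbon para to a benzyloxy group and may ionise before the hindered phenol attacks. That would erode the C2 configuration towards the 2,3-trans epimer or lead to elimination. Fallback, setting out from Weinreb amide 26 and returning at flavan 31, with ring B carried as a bromoarene that cannot stabilise the benzylic cation: 4-bromophenyllithium F5 (from 1,4-dibromobenzene and n-BuLi, THF, −78 °C) adds to 26 to give (2R,3R)-2-(benzyloxy)-1-(4-bromophenyl)-3-[3,4-bis(benzyloxy)-2-hydroxyphenyl]-3-ArL-propan-1-one F6. Zn(BH4)2 reduction gives the anti alcohol (1S,2R,3R)-2-(benzyloxy)-1-(4-bromophenyl)-3-[3,4-bis(benzyloxy)-2-hydroxyphenyl]-3-ArL-propan-1-ol F7. Mitsunobu closure (PPh3, DIAD, THF) gives (2R,3R,4R)-3,7,8-tris(benzyloxy)-2-(4-bromophenyl)-4-ArL-chromane F8. Palladium-catalysed C–O coupling of F8 with benzyl alcohol ([PdCl(C3H5)]2, RockPhos, Cs2CO3, toluene, 90 °C) then installs the 4′-benzyloxy group and gives 31.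

**Further compounds**

F1 | step 15 | 1-[2,3-bis(benzyloxy)-6-(4,4,5,5-tetramethyl-1,3,2-dioxaborolan-2-yl)phenyl]ethan-1-one | CC(=O)c1c(B2OC(C)(C)C(C)(C)O2)ccc(OCc2ccccc2)c1OCc1ccccc1
F2 | step 15 | (E)-1-[2,3-bis(benzyloxy)-6-(4,4,5,5-tetramethyl-1,3,2-dioxaborolan-2-yl)phenyl]-3-ArL-prop-2-en-1-one | O=C(/C=C/c3cc4c(c(OCc5ccccc5)c3OCc5ccccc5)O[C@H](c3ccc(OCc5ccccc5)cc3)[C@@H](O[Si](C)(C)C(C)(C)C)[C@@H]4O[Si](C)(C)C(C)(C)C)c1c(B2OC(C)(C)C(C)(C)O2)ccc(OCc2ccccc2)c1OCc1ccccc1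
F3 | step 16 | 2-ArL-4,4,5,5-tetramethyl-1,3,2-dioxaborolane (lower-unit 6-boronate) | CC1(C)OB(OC1(C)C)c3cc4c(c(OCc5ccccc5)c3OCc5ccccc5)O[C@H](c3ccc(OCc5ccccc5)cc3)[C@@H](O[Si](C)(C)C(C)(C)C)[C@@H]4O[Si](C)(C)C(C)(C)C
F4 | step 16 | 7,8-bis(benzyloxy)-2H-chromen-2-one | O=c1ccc2ccc(OCc3ccccc3)c(OCc3ccccc3)c2o1
F5 | step 22 | 4-bromophenyllithium | [Li]c1ccc(Br)cc1
F6 | step 22 | (2R,3R)-2-(benzyloxy)-1-(4-bromophenyl)-3-[3,4-bis(benzyloxy)-2-hydroxyphenyl]-3-ArL-propan-1-one | O=C(c1ccc(Br)cc1)[C@H](OCc6ccccc6)[C@@H](c3cc4c(c(OCc5ccccc5)c3OCc5ccccc5)O[C@H](c3ccc(OCc5ccccc5)cc3)[C@@H](O[Si](C)(C)C(C)(C)C)[C@@H]4O[Si](C)(C)C(C)(C)C)c1ccc(OCc5ccccc5)c(OCc5ccccc5)c1O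
F7 | step 22 | (1S,2R,3R)-2-(benzyloxy)-1-(4-bromophenyl)-3-[3,4-bis(benzyloxy)-2-hydroxyphenyl]-3-ArL-propan-1-ol | O[C@@H](c1ccc(Br)cc1)[C@H](OCc6ccccc6)[C@@H](c3cc4c(c(OCc5ccccc5)c3OCc5ccccc5)O[C@H](c3ccc(OCc5ccccc5)cc3)[C@@H](O[Si](C)(C)C(C)(C)C)[C@@H]4O[Si](C)(C)C(C)(C)C)c1ccc(OCc5ccccc5)c(OCc5ccccc5)c1O
F8 | step 22 | (2R,3R,4R)-3,7,8-tris(benzyloxy)-2-(4-bromophenyl)-4-ArL-chromane | Brc1ccc([C@H]2Oc3c(ccc(OCc5ccccc5)c3OCc5ccccc5)[C@H](c3cc4c(c(OCc5ccccc5)c3OCc5ccccc5)O[C@H](c3ccc(OCc5ccccc5)cc3)[C@@H](O[Si](C)(C)C(C)(C)C)[C@@H]4O[Si](C)(C)C(C)(C)C)[C@H]2OCc6ccccc6)cc1
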